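## The problem

The target 11 is a C2-symmetric 2,2'-biphenol in which two benzene rings are joined through C1–C1' and each ring carries OH at C2, OMe at C3, a 2-carboxyethyl chain at C5 and hydrogen at C4 and C6. It has no stereocentre and its axis, flanked by only two ortho hydroxyls, rotates freely, so nothing has to be set stereochemically, no centre can direct another, and the task is purely regiochemical. The biaryl bond must sit ortho to each hydroxyl, the 1,2,3,5 pattern must be the same on both rings, and two three-carbon acid chains must reach C5 and C5' at the right oxidation level. The electron-rich guaiacol-type biphenol is easily oxidised to quinones and its 2,2'-oxygenation invites dibenzofuran closure, so it should be unveiled last. The acids are best carried as ethyl esters, which rules out strongly nucleophilic or hydridic reagents on the way. The enabling feature is that the hydroxyl carbons C2 and C2' flank the C1–C1' bond while C6 and C6' carry only hydrogen. A two-carbon bridge from C2 to C2' turns the skeleton into a phenanthrene in which C1/C1' are C4a/C4b, C2/C2' are C10a/C8a, the bridge is C9=C10, the methoxy groups sit at C1/C8 and the chains at C3/C6. The C4a–C4b bond between two ortho C–H carbons is the bond that a stilbene photocyclisation makes, and C9=C10 is the one alkene-like bond of a phenanthrene, so it can be excised and replaced by the two hydroxyls.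

## Retrosynthesis

**11 from 10.** The last cut is through four ester C–O bonds: the two aryl formates and the two ethyl esters of diethyl bis(formate) 10. One mild saponification frees phenols and acids together, so the oxidation-prone biphenol diacid 11 appears only at the end. The forward step needs only aqueous LiOH with air excluded.

**10 from 9.** The two aryl C–O bonds are traced back to aryl C–CHO bonds of dialdehyde 9 (Baeyer–Villiger retron). Oxygen is delivered exactly where carbon sat, so no regiochemical question arises. Routes through a cation, radical or metal centre at C2 would be trapped by the 2'-substituent, whereas a concerted aryl migration offers no such centre. The forward reaction needs aryl, not hydride, to migrate; the ortho methoxy and para alkyl groups provide for that.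

**9 from 7.** The two formyl carbons are reconnected as the C9=C10 bond of phenanthrene 7, the forward step passing through methoxy hydroperoxide 8. This trades two carbonyl groups for one symmetric arene. The forward reaction must cleave the K-region bond without touching the methoxy-bearing outer rings.

**7 from 4 (key cut).** The C4a–C4b bond of 7 is cut, leading to E-stilbene 4; in the forward sense the Z isomer 5 and the dihydrophenanthrene 6 are passed through. A direct intermolecular coupling of two 1,2,3,5-substituted rings would need a halogen or metal on each, or a phenol coupling of uncertain regiochemistry. The tethered closure needs no functional group on the two carbons that are joined. Stilbene 4 has no biaryl bond and is symmetric. The forward step must close at the ortho C–H and not at the ortho C–OMe. Each ring has a single ortho hydrogen, and the chain is para to the alkene carbon, so no further regioisomer can arise.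

**4 from 3.** The central C=C is cut into two identical molecules of aldehyde 3, to be joined by McMurry coupling. A Wittig route would need two different halves and three more steps. The forward reaction must couple aryl aldehydes in the presence of aliphatic esters; alkene geometry does not matter because light equilibrates it.

**3 from 1 and 2.** The aryl–CH2 bond is cut to aryl bromide 1 and zinc homoenolate 2. A Negishi coupling brings in the whole chain at its final oxidation level in one step. A Heck reaction with an acrylate would need a subsequent hydrogenation that competes with the aldehyde. The forward step relies on the inertness of alkylzinc halides towards aldehydes.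

## Roads not taken

**Alternative 1:** The cut is at both aryl C5–CH2 bonds, traced back to O-allyl groups. Heating the bis(allyl ether) 2,2'-bis(allyloxy)-3,3'-dimethoxybiphenyl A1 should move each allyl group by a [3,3] shift to a blocked ortho carbon and on by a Cope shift to C5. The product would be 5,5'-diallyl-3,3'-dimethoxybiphenyl-2,2'-diol A2. Ether A1 would be made by twofold O-allylation of 3,3'-dimethoxybiphenyl-2,2'-diol A3.
- Merits: the key step is purely thermal, easy to scale, regiospecific because both ortho positions of A1 are blocked, and it frees the phenols as it forms the C–C bonds. The biaryl and its oxygen pattern are already in place in A3, and no carbon is thrown away.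
- Weak points: A2 carries allyl groups, not propanoic acids. Each terminal alkene would need anti-Markovnikov hydroboration and oxidation to the acid, with the phenols protected, which is about four further steps. A3 is not trivially available, because ortho,ortho coupling of a para-unsubstituted methoxyphenol is unselective and a directed route is needed.
- Comparison: the operationally simpler key step and the better atom economy are real advantages. The chosen plan sets against them chains at the final oxidation level from step 1, no protecting groups, and a shorter overall sequence.

**Alternative 2:** Each ring is cut at C1–C6 and C3–C4, leading to 1,6-dimethoxyhexane-2,5-dione A4 and two equivalents of the 2-(3-methoxy-3-oxopropyl)vinamidinium hexafluorophosphate A5. A twofold [3+3] condensation, in which each ketone of A4 uses both alpha carbons, would give the dimethyl ester of the target, A6.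
- Merits: it is the most convergent of all plans. Four C–C bonds and both rings form in one operation, every substituent is in place, and A6 is one hydrolysis from the target. If it worked it would be shorter than the chosen route.
- Weak points: this benzannulation is established for ketones with activated alpha carbons (aryl or ester), not for alpha-alkoxy dialkyl ketones. A4 is a 1,4-diketone that under base can cyclise on itself by aldol reaction. Its inner alpha carbons, the future C1 and C1', are adjacent, so the second annulation must take place next to a newly formed ring. A5 has to be prepared first.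
- Comparison: the gain in brevity rests on a key step without precedent for this substrate class. The chosen plan is longer, but each step has close precedent.

**Alternative 3:** The cut is at the terminal CH2–C(=O) bonds of both chains. The divinylbiaryl 2,2'-bis(benzyloxy)-5,5'-diethenyl-3,3'-dimethoxybiphenyl A7 would react with CO and methanol under Pd(OAc)2, 1,2-bis(di-tert-butylphosphinomethyl)benzene and CH3SO3H. The product would be dimethyl 3,3'-[6,6'-bis(benzyloxy)-5,5'-dimethoxybiphenyl-3,3'-diyl]dipropanoate A8. Diester A8 would then need hydrogenolysis of the benzyl ethers and saponification to reach the target.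
- Merits: A7 should be reachable by benzylation and Wittig methylenation of 6,6'-dihydroxy-5,5'-dimethoxybiphenyl-3,3'-dicarbaldehyde A9. Dialdehyde A9 is the oxidative dimer of a cheap phenolic aldehyde, so biaryl bond and oxygenation come almost free. No carbon is excised and no photochemistry or ozone is needed. The step count is similar to the chosen route.
- Weak points: styrenes are the alkenes for which branched insertion is electronically favoured, and with two sites in A7 any leakage multiplies. The vinyl groups are para to an alkoxy group and liable to acid-induced oligomerisation under the sulfonic acid promoter. Pressurised CO and two benzyl protecting groups are required.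
- Comparison: this road is better in atom economy and in the availability of the biaryl. The chosen plan sets against it a regiochemically unambiguous chain introduction by Negishi coupling, no protecting groups and no pressure equipment. It pays for this with the three-step excision of the two bridge carbons.

Key step: step 3

Assumption: reagent 2 is used as its commercial 0.5 M solution in THF; the target has no stereocentre and a freely rotating axis, so no stereochemical element needs to be set.

## Route

Step 1
Reactants: 1 4-bromo-2-methoxybenzaldehyde; 2 3-ethoxy-3-oxopropylzinc bromide
Product: 3 ethyl 3-(4-formyl-3-methoxyphenyl)propanoate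
Conditions: 2 (0.5 M in THF, 1.3 equiv), Pd(OAc)2 (2 mol %), SPhos (2-dicyclohexylphosphino-2',6'-dimethoxybiphenyl, 4 mol %), THF, 25 to 50 °C
Reagents that add atoms: none
Why: Negishi cross-coupling: zerovalent palladium formed in situ inserts into the C–Br bond, which the para formyl group activates, and transmetalation with the primary alkylzinc bromide followed by reductive elimination gives the arylpropanoate; alkylzinc halides do not add to aldehydes or esters under these conditions, and the bulky biarylphosphine lets reductive elimination outrun beta-hydride elimination.

Step 2
Reactants: 3 ethyl 3-(4-formyl-3-methoxyphenyl)propanoate (two molecules)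
Product: 4 diethyl 3,3'-[(E)-ethene-1,2-diylbis(3-methoxy-4,1-phenylene)]dipropanoate
Conditions: TiCl4, Zn dust, pyridine, THF, 0 °C then reflux
Reagents that add atoms: none
Why: McMurry reductive coupling: low-valent titanium generated from TiCl4 and Zn joins two aldehyde carbonyls to a titanium-bound 1,2-diolate and deoxygenates it at reflux to the stilbene, mainly E; aromatic aldehydes couple far faster than aliphatic esters, so the ester chains should survive a short reaction time, and the alkene geometry is immaterial because light equilibrates it in step 3.

Step 3
Reactants: 4 diethyl 3,3'-[(E)-ethene-1,2-diylbis(3-methoxy-4,1-phenylene)]dipropanoate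
Product: 7 diethyl 3,3'-(1,8-dimethoxyphenanthrene-3,6-diyl)dipropanoate, via Z-stilbene diester 5 (not isolated), via trans-4a,4b-dihydrophenanthrene diester 6 (not isolated)
Conditions: hν (medium-pressure Hg lamp, Pyrex filter), I2 (1.1 equiv), methyloxirane (excess), toluene (about 2 mM, degassed), argon, rt
Reagents that add atoms: none
Why: This is a Mallory-type oxidative photocyclisation of a stilbene, the closest known case being the iodine-mediated conversion of ortho-methoxystilbenes into 1-methoxyphenanthrenes. Light first equilibrates 4 with the Z isomer 5, whose excited singlet state, a cis-hexatriene made of the alkene and one C=C of each ring, closes by conrotatory 6-pi electrocyclisation between the two ortho C–H carbons; this forms the C4a–C4b bond and the central six-membered ring B. The closure product is the trans-4a,4b-dihydrophenanthrene 6 (racemic, trans by conrotation), and its two stereocentres vanish when iodine removes both hydrogens, so no stereocentre reaches 7. One equivalent of I2 is the oxidant and methyloxirane removes the HI as 1-iodopropan-2-ol, which keeps HI from reducing the alkene or cleaving the ethers and makes air unnecessary. The selectivity needed is closure at the ortho C–H of each ring and not at the methoxy-bearing ortho carbon: each ring has only one ortho hydrogen, closure there is trapped irreversibly by dehydrogenation, whereas a dihydrophenanthrene closed at C–OMe can only revert or lose methanol slowly in the absence of acid. Because the chain is para to the alkene carbon, no regioisomer from a meta substituent can arise and the new bay region carries only hydrogen. High dilution suppresses [2+2] dimerisation of the stilbene.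

Step 4
Reactants: 7 diethyl 3,3'-(1,8-dimethoxyphenanthrene-3,6-diyl)dipropanoate
Product: 9 diethyl 3,3'-(6,6'-diformyl-5,5'-dimethoxybiphenyl-3,3'-diyl)dipropanoate, via methoxy hydroperoxide aldehyde 8 (not isolated)
Conditions: O3 (1.0 equiv), CH2Cl2/MeOH, −78 °C; then Me2S, −78 °C to rt
Reagents that add atoms: ozone, [O-][O+]=O (methanol, CO, enters intermediate 8 only)
Why: Ozonolysis: ozone adds to the C9=C10 bond, by far the most alkene-like bond of a phenanthrene, the carbonyl oxide is trapped by methanol as methoxy hydroperoxide 8, and Me2S reduces it to the second aldehyde; one equivalent of ozone at −78 °C should leave the methoxy-substituted outer rings intact.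

Step 5
Reactants: 9 diethyl 3,3'-(6,6'-diformyl-5,5'-dimethoxybiphenyl-3,3'-diyl)dipropanoate
Product: 10 diethyl 3,3'-[6,6'-bis(formyloxy)-5,5'-dimethoxybiphenyl-3,3'-diyl]dipropanoate
Conditions: mCPBA (3 equiv), CH2Cl2, 0 °C to rt
Reagents that add atoms: mCPBA (3-chloroperoxybenzoic acid), OOC(=O)c1cccc(Cl)c1
Why: Baeyer–Villiger (Dakin-type) oxidation: the peracid adds to each formyl group and the electron-rich aryl group (ortho methoxy, para alkyl) migrates to oxygen in preference to hydride, giving the aryl formate with oxygen on the former C–CHO carbon; the concerted migration leaves no cationic or radical centre that the neighbouring ring could trap.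

Step 6
Reactants: 10 diethyl 3,3'-[6,6'-bis(formyloxy)-5,5'-dimethoxybiphenyl-3,3'-diyl]dipropanoate
Product: 11 3,3'-(6,6'-dihydroxy-5,5'-dimethoxybiphenyl-3,3'-diyl)dipropanoic acid
Conditions: LiOH, THF/H2O (degassed), rt; then aq. HCl
Reagents that add atoms: lithium hydroxide, [Li+].[OH-], in water, O (the hydroxide oxygen becomes one oxygen of each carboxyl group)
Why: Saponification: hydroxide cleaves the two very labile aryl formates and the two ethyl esters by acyl substitution and acidification gives the free diacid biphenol; degassed solvents guard the electron-rich biphenolate against air oxidation.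

## Compound list

1 | 4-bromo-2-methoxybenzaldehyde | COc1cc(Br)ccc1C=O | starting material
2 | 3-ethoxy-3-oxopropylzinc bromide | CCOC(=O)CC[Zn]Br | starting material
3 | ethyl 3-(4-formyl-3-methoxyphenyl)propanoate | CCOC(=O)CCc1ccc(C=O)c(OC)c1 | intermediate
4 | diethyl 3,3'-[(E)-ethene-1,2-diylbis(3-methoxy-4,1-phenylene)]dipropanoate | CCOC(=O)CCc1ccc(/C=C/c2ccc(CCC(=O)OCC)cc2OC)c(OC)c1 | intermediate
5 | diethyl 3,3'-[(Z)-ethene-1,2-diylbis(3-methoxy-4,1-phenylene)]dipropanoate (formed in the flask in step 3) | CCOC(=O)CCc1ccc(/C=C\c2ccc(CCC(=O)OCC)cc2OC)c(OC)c1 | intermediate
6 | diethyl 3,3'-[(4aR*,4bR*)-1,8-dimethoxy-4a,4b-dihydrophenanthrene-3,6-diyl]dipropanoate (trans, racemic, one enantiomer drawn; formed in the flask in step 3) | COC1=CC(CCC(=O)OCC)=C[C@H]2C1=CC=C1C(OC)=CC(CCC(=O)OCC)=C[C@@H]12 | intermediate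
7 | diethyl 3,3'-(1,8-dimethoxyphenanthrene-3,6-diyl)dipropanoate | CCOC(=O)CCc1cc(OC)c2ccc3c(OC)cc(CCC(=O)OCC)cc3c2c1 | intermediate
8 | diethyl 3,3'-{6-formyl-6'-[hydroperoxy(methoxy)methyl]-5,5'-dimethoxybiphenyl-3,3'-diyl}dipropanoate (peroxyacetal carbon of undefined configuration; formed in the flask in step 4) | CCOC(=O)CCc1cc(OC)c(C=O)c(c1)-c1cc(CCC(=O)OCC)cc(OC)c1C(OC)OO | intermediate
9 | diethyl 3,3'-(6,6'-diformyl-5,5'-dimethoxybiphenyl-3,3'-diyl)dipropanoate | CCOC(=O)CCc1cc(OC)c(C=O)c(c1)-c1cc(CCC(=O)OCC)cc(OC)c1C=O | intermediate
10 | diethyl 3,3'-[6,6'-bis(formyloxy)-5,5'-dimethoxybiphenyl-3,3'-diyl]dipropanoate | CCOC(=O)CCc1cc(OC)c(OC=O)c(c1)-c1cc(CCC(=O)OCC)cc(OC)c1OC=O | intermediate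
11 | 3,3'-(6,6'-dihydroxy-5,5'-dimethoxybiphenyl-3,3'-diyl)dipropanoic acid | COc1cc(CCC(=O)O)cc(-c2cc(CCC(=O)O)cc(OC)c2O)c1O | target

## Step count and risks

Total: 6 steps. Longest linear sequence: 6 steps (1 to 11).

**Step 3 (key step).** The most likely failure is closure onto the methoxy-bearing ortho carbon followed by loss of methanol, which erodes one methoxy group. Conversion may also be slow on scale, because the phenanthrene competes for light and the stilbene dimerises by [2+2] addition once the concentration is raised. Fallback: make the biaryl bond by metal-mediated coupling instead of light. Setting out from 3, a Pd(OAc)2-catalysed ortho C–H bromination through a transient imine directing group (amine additive, N-bromosuccinimide) can reach only the one free position ortho to the formyl group. It should give ethyl 3-(3-bromo-4-formyl-5-methoxyphenyl)propanoate F1. Ullmann homocoupling of F1 with Cu powder in DMF should then give dialdehyde 9 directly, where the route is rejoined; steps 2 to 4 are bypassed.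

**Step 4.** The most likely failure is over-oxidation: once the C9=C10 bond is consumed, ozone starts to attack the methoxy-activated outer rings, and inexact dosing degrades the material. Fallback: cleave the K-region bond in two stages with reagents that do not touch arenes. Setting out from 7, OsO4 in pyridine should dihydroxylate only the C9=C10 bond to give diethyl 3,3'-[(9R,10S)-9,10-dihydroxy-1,8-dimethoxy-9,10-dihydrophenanthrene-3,6-diyl]dipropanoate F2 (cis, meso). NaIO4 in aqueous THF then cleaves the diol F2 to 9, where the route is rejoined.

**Step 5.** Three things may go wrong. Hydride may migrate instead of aryl at the doubly ortho-substituted formyl groups, which gives carboxylic acids. The peracid adduct may add to the neighbouring formyl group. Excess peracid may oxidise phenol released prematurely from the formate. Fallback: carry out the oxygen insertion on methyl ketones, where no hydride can migrate and the carbonyl is less prone to neighbouring-group addition. Setting out from 9, MeTi(OiPr)3 adds to aldehydes but not to esters and should give diethyl 3,3'-[6,6'-bis(1-hydroxyethyl)-5,5'-dimethoxybiphenyl-3,3'-diyl]dipropanoate F3 as a mixture of diastereomers. Swern oxidation of F3 gives diethyl 3,3'-(6,6'-diacetyl-5,5'-dimethoxybiphenyl-3,3'-diyl)dipropanoate F4. Baeyer–Villiger oxidation of F4 with mCPBA, with the electron-rich aryl group migrating in preference to methyl, gives diethyl 3,3'-[6,6'-bis(acetyloxy)-5,5'-dimethoxybiphenyl-3,3'-diyl]dipropanoate F5. LiOH in degassed aqueous THF then cleaves the acetates and ethyl esters of F5 to the target 11, where the route is rejoined.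

**Step 2.** The ester groups may enter reductive side reactions (ester–aldehyde coupling), the coupling may stall at the pinacol stage, or the stilbene may be over-reduced to the bibenzyl. Fallback: reverse the order of the first two steps so that no ester is present during the reductive coupling. Setting out from 1, McMurry coupling (TiCl4, Zn, THF, reflux) should give 1,1'-[(E)-ethene-1,2-diyl]bis(4-bromo-2-methoxybenzene) F6, since aryl bromides tolerate low-valent titanium. A twofold Negishi coupling of F6 with 2 (Pd(OAc)2, SPhos, THF) then gives stilbene 4, where the route is rejoined.

## Further compounds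

F1 | step 3 | ethyl 3-(3-bromo-4-formyl-5-methoxyphenyl)propanoate | CCOC(=O)CCc1cc(Br)c(C=O)c(OC)c1
F2 | step 4 | diethyl 3,3'-[(9R,10S)-9,10-dihydroxy-1,8-dimethoxy-9,10-dihydrophenanthrene-3,6-diyl]dipropanoate (cis, meso) | CCOC(=O)CCc1cc(OC)c2[C@H](O)[C@H](O)c3c(OC)cc(CCC(=O)OCC)cc3-c2c1
F3 | step 5 | diethyl 3,3'-[6,6'-bis(1-hydroxyethyl)-5,5'-dimethoxybiphenyl-3,3'-diyl]dipropanoate (mixture of diastereomers, configuration not defined) | CCOC(=O)CCc1cc(OC)c(C(C)O)c(c1)-c1cc(CCC(=O)OCC)cc(OC)c1C(C)O
F4 | step 5 | diethyl 3,3'-(6,6'-diacetyl-5,5'-dimethoxybiphenyl-3,3'-diyl)dipropanoate | CCOC(=O)CCc1cc(OC)c(C(C)=O)c(c1)-c1cc(CCC(=O)OCC)cc(OC)c1C(C)=O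
F5 | step 5 | diethyl 3,3'-[6,6'-bis(acetyloxy)-5,5'-dimethoxybiphenyl-3,3'-diyl]dipropanoate | CCOC(=O)CCc1cc(OC)c(OC(C)=O)c(c1)-c1cc(CCC(=O)OCC)cc(OC)c1OC(C)=O
F6 | step 2 | 1,1'-[(E)-ethene-1,2-diyl]bis(4-bromo-2-methoxybenzene) | COc1cc(Br)ccc1/C=C/c1ccc(Br)cc1OC
A1 | alternative 1 | 2,2'-bis(allyloxy)-3,3'-dimethoxybiphenyl | C=CCOc1c(OC)cccc1-c1cccc(OC)c1OCC=C
A2 | alternative 1 | 5,5'-diallyl-3,3'-dimethoxybiphenyl-2,2'-diol | C=CCc1cc(OC)c(O)c(c1)-c1cc(CC=C)cc(OC)c1O
A3 | alternative 1 | 3,3'-dimethoxybiphenyl-2,2'-diol | COc1cccc(c1O)-c1cccc(OC)c1O
A4 | alternative 2 | 1,6-dimethoxyhexane-2,5-dione | COCC(=O)CCC(=O)COC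
A5 | alternative 2 | N-[3-(dimethylamino)-2-(3-methoxy-3-oxopropyl)prop-2-en-1-ylidene]-N-methylmethanaminium hexafluorophosphate | COC(=O)CCC(C=[N+](C)C)=CN(C)C.F[P-](F)(F)(F)(F)F
A6 | alternative 2 | dimethyl 3,3'-(6,6'-dihydroxy-5,5'-dimethoxybiphenyl-3,3'-diyl)dipropanoate | COC(=O)CCc1cc(OC)c(O)c(c1)-c1cc(CCC(=O)OC)cc(OC)c1O
A7 | alternative 3 | 2,2'-bis(benzyloxy)-5,5'-diethenyl-3,3'-dimethoxybiphenyl | C=Cc1cc(OC)c(OCc2ccccc2)c(c1)-c1cc(C=C)cc(OC)c1OCc1ccccc1
A8 | alternative 3 | dimethyl 3,3'-[6,6'-bis(benzyloxy)-5,5'-dimethoxybiphenyl-3,3'-diyl]dipropanoate | COC(=O)CCc1cc(OC)c(OCc2ccccc2)c(c1)-c1cc(CCC(=O)OC)cc(OC)c1OCc1ccccc1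
A9 | alternative 3 | 6,6'-dihydroxy-5,5'-dimethoxybiphenyl-3,3'-dicarbaldehyde | COc1cc(C=O)cc(c1O)-c1cc(C=O)cc(OC)c1O
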